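**Assumption:** all‑E geranylgeraniol (≥95 % isomeric purity) is taken as a purchasable starting material.
**Abbreviation:** GG = (2E,6E,10E)-3,7,11,15-tetramethylhexadeca-2,6,10,14-tetraen-1-yl.

## Retrosynthetic overview

1. The C4–O bond is made last, by an oxygenation of the silyl dienol ether of (5R)-2-methyl-5-GG-cyclohex-2-enone that places oxygen cis to the C5 side chain (key step, sets C4).
2. That enone comes from regioselective desaturation of (5S)-2-methyl-5-GG-cyclohexanone, itself from CuH asymmetric conjugate reduction of 6-methyl-3-GG-cyclohex-2-enone (sets C5).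
3. The β‑GG enone comes from Birch reduction/hydrolysis of 2-methyl-5-GG-anisole, made from an aryl Grignard and geranylgeranyl bromide (the all‑E chain is used only as an electrophile).
4. No ring is formed: the single carbocycle is carried in from the aromatic starting material and dearomatised.

## Route

Step 1
Reactants: 1 (2E,6E,10E)-geranylgeraniol
Product: 2 (2E,6E,10E)-geranylgeranyl bromide
Conditions: PBr3 (0.4 equiv), Et2O, −10 °C, 30 min; crude bromide used at once
Reagents that add atoms: phosphorus tribromide, BrP(Br)Br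
Why: PBr3 bromination of a primary allylic alcohol (SN2 on the phosphite ester) at low temperature keeps the 2E geometry and creates no stereocentre.

Step 2
Reactants: 2 geranylgeranyl bromide; 3 4-bromo-2-methoxy-1-methylbenzene
Product: 5 2-methoxy-1-methyl-4-GG-benzene, via aryl Grignard 4 (not isolated)
Conditions: 3, Mg, THF, 40 °C; then 2, Li2CuCl4 (3 mol %), THF, −30 → 0 °C
Reagents that add atoms: none
Why: Kochi-type copper-catalysed Grignard–allylic bromide coupling attacks the primary (α) carbon of the configurationally stable bromide, so the chain is attached with all double bonds E.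

Step 3
Reactants: 5 2-methoxy-1-methyl-4-GG-benzene
Product: 8 (±)-6-methyl-3-GG-cyclohex-2-en-1-one, via Birch diene 6 (not isolated), via deconjugated enone 7 (not isolated)
Conditions: Li, NH3(l)/THF/t-BuOH, −78 °C, then NH4Cl; (CO2H)2, THF/MeOH/H2O, rt; DBU (0.2 equiv), CH2Cl2, rt
Reagents that add atoms: water, O
Why: Birch reduction keeps the OMe- and alkyl-bearing carbons sp2 and leaves the isolated chain alkenes alone, enol ether hydrolysis gives the β,γ-enone and DBU moves the ring alkene into conjugation (as in the thymol methyl ether to piperitone sequence); the methyl-bearing centre stays racemic because it becomes sp2 in step 5.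

Step 4
Reactants: 8 (±)-6-methyl-3-GG-cyclohex-2-en-1-one
Product: 9 (5S)-2-methyl-5-GG-cyclohexan-1-one (C2 epimers)
Conditions: Cu(OAc)2·H2O (3 mol %), (R)-DTBM-SEGPHOS (3.3 mol %), (EtO)2MeSiH (2 equiv), t-BuOH (1.1 equiv), toluene, 0 °C
Reagents that add atoms: none
Why: Copper hydride asymmetric conjugate reduction (Buchwald–Lipshutz type) delivers hydride to one face of the enone β-carbon only, leaves isolated alkenes untouched and sets C5 as S by ligand control (the ligand antipode is used if the observed sense is opposite); the C2 epimers converge in step 5.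

Step 5
Reactants: 9 (5S)-2-methyl-5-GG-cyclohexan-1-one
Product: 11 (5R)-2-methyl-5-GG-cyclohex-2-en-1-one, via TMS enol ether 10 (not isolated)
Conditions: TMSCl, NaI, Et3N, MeCN, rt; then Pd(OAc)2 (1.05 equiv), MeCN, rt
Reagents that add atoms: none
Why: In situ TMSI/Et3N gives the thermodynamic, more substituted silyl enol ether and Saegusa–Ito oxidation (Pd(II) enolate, β-hydride elimination) installs the C2=C3 alkene; C5 is untouched and its descriptor changes from S to R only through CIP priorities.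

Step 6
Reactants: 11 (5R)-2-methyl-5-GG-cyclohex-2-en-1-one
Product: 13 (5S)-1-(tert-butyldimethylsilyloxy)-2-methyl-5-GG-cyclohexa-1,3-diene, via potassium dienolate 12 (not isolated)
Conditions: t-BuOK (1.3 equiv), THF/DMPU, −20 °C, 30 min; TBSCl (1.5 equiv), −20 °C → rt; Et3N-deactivated silica
Reagents that add atoms: tert-butyldimethylsilyl chloride, CC(C)(C)[Si](C)(C)Cl
Why: Thermodynamic γ-deprotonation of the enone gives the linear (extended) dienolate, which is O-silylated to the 1-silyloxy-1,3-diene (silyl dienol ether formation); C5 is not touched.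

Step 7
Reactants: 13 (5S)-1-(tert-butyldimethylsilyloxy)-2-methyl-5-GG-cyclohexa-1,3-diene
Product: 16 (4S,5S)-4-hydroxy-2-methyl-5-GG-cyclohex-2-en-1-one (target), via allyl iodane 14 (not isolated), via trifluoroacetate ester 15 (not isolated)
Conditions: PhI(O2CCF3)2 (1.05 equiv), n-Bu4N O2CCF3 (2 equiv), CH2Cl2, −78 °C, 30 min; then sat. aq NaHCO3/THF, 0 °C → rt
Reagents that add atoms: [bis(trifluoroacetoxy)iodo]benzene, O=C(OI(OC(=O)C(F)(F)F)c1ccccc1)C(F)(F)F
Why: Proposed new method: stereoinvertive vinylogous (γ) oxygenation of a silyl dienol ether by a λ3-iodane, in which the bulky PhI(O2CCF3)+ electrophile bonds to C4 on the face anti to the C5 side chain (C2 is blocked as a tetrasubstituted carbon and the O-silyl group prevents an O-bound iodine enolate) and trifluoroacetate then displaces the hypernucleofugal PhI by SN2 with inversion (SN1 is disfavoured at a γ-keto allylic carbon, anti-E2 toward C5 is impossible because C5–H is syn to iodine, and the silyl dienol ether outcompetes the chain alkenes at −78 °C), so oxygen ends up cis to the side chain and bicarbonate hydrolysis of the ester gives the (4S,5S) alcohol; the closest known reaction type is α-oxygenation of ketone silyl enol ethers with PhI(OAc)2, PhIO–BF3 or Koser's reagent through C-bound iodonium enolates.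

## Compound list

1 | (2E,6E,10E)-geranylgeraniol (GG–OH) | CC(C)=CCC/C(C)=C/CC/C(C)=C/CC/C(C)=C/CO | starting material
2 | (2E,6E,10E)-geranylgeranyl bromide (GG–Br) | CC(C)=CCC/C(C)=C/CC/C(C)=C/CC/C(C)=C/CBr | intermediate
3 | 4-bromo-2-methoxy-1-methylbenzene (5-bromo-2-methylanisole) | COc1cc(Br)ccc1C | starting material
4 | (3-methoxy-4-methylphenyl)magnesium bromide | COc1cc([Mg]Br)ccc1C | intermediate
5 | 2-methoxy-1-methyl-4-GG-benzene | CC(C)=CCC/C(C)=C/CC/C(C)=C/CC/C(C)=C/Cc1ccc(C)c(OC)c1 | intermediate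
6 | 1-methoxy-2-methyl-5-GG-cyclohexa-1,4-diene | CC(C)=CCC/C(C)=C/CC/C(C)=C/CC/C(C)=C/CC1=CCC(C)=C(OC)C1 | intermediate
7 | (±)-2-methyl-5-GG-cyclohex-4-en-1-one | CC(C)=CCC/C(C)=C/CC/C(C)=C/CC/C(C)=C/CC1=CCC(C)C(=O)C1 | intermediate
8 | (±)-6-methyl-3-GG-cyclohex-2-en-1-one | CC(C)=CCC/C(C)=C/CC/C(C)=C/CC/C(C)=C/CC1=CC(=O)C(C)CC1 | intermediate
9 | (5S)-2-methyl-5-GG-cyclohexan-1-one (C2 epimers) | CC(C)=CCC/C(C)=C/CC/C(C)=C/CC/C(C)=C/C[C@H]1CC(=O)C(C)CC1 | intermediate
10 | (5S)-2-methyl-5-GG-1-(trimethylsilyloxy)cyclohex-1-ene | CC(C)=CCC/C(C)=C/CC/C(C)=C/CC/C(C)=C/C[C@H]1CC(O[Si](C)(C)C)=C(C)CC1 | intermediate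
11 | (5R)-2-methyl-5-GG-cyclohex-2-en-1-one | CC(C)=CCC/C(C)=C/CC/C(C)=C/CC/C(C)=C/C[C@H]1CC(=O)C(C)=CC1 | intermediate
12 | potassium (5S)-2-methyl-5-GG-cyclohexa-1,3-dien-1-olate | CC(C)=CCC/C(C)=C/CC/C(C)=C/CC/C(C)=C/C[C@H]1CC([O-])=C(C)C=C1.[K+] | intermediate
13 | (5S)-1-(tert-butyldimethylsilyloxy)-2-methyl-5-GG-cyclohexa-1,3-diene | CC(C)=CCC/C(C)=C/CC/C(C)=C/CC/C(C)=C/C[C@H]1CC(O[Si](C)(C)C(C)(C)C)=C(C)C=C1 | intermediate
14 | (4R,5S)-2-methyl-4-[phenyl(trifluoroacetoxy)-λ3-iodanyl]-5-GG-cyclohex-2-en-1-one (trans) | CC(C)=CCC/C(C)=C/CC/C(C)=C/CC/C(C)=C/C[C@H]1CC(=O)C(C)=C[C@@H]1I(OC(=O)C(F)(F)F)c2ccccc2 | intermediate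
15 | (4S,5S)-2-methyl-4-(trifluoroacetoxy)-5-GG-cyclohex-2-en-1-one (cis) | CC(C)=CCC/C(C)=C/CC/C(C)=C/CC/C(C)=C/C[C@H]1CC(=O)C(C)=C[C@H]1OC(=O)C(F)(F)F | intermediate
16 | (4S,5S)-4-hydroxy-2-methyl-5-[(2E,6E,10E)-3,7,11,15-tetramethylhexadeca-2,6,10,14-tetraen-1-yl]cyclohex-2-en-1-one (cis) | CC(C)=CCC/C(C)=C/CC/C(C)=C/CC/C(C)=C/C[C@H]1CC(=O)C(C)=C[C@H]1O | target

## Step count and risks

Total step count: 7. Longest linear sequence: 7 steps (1 → 16); aryl bromide 3 enters in step 2.

The three steps most likely to fail are 7, 5 and 4.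

**Step 7** is the new reaction. Its risks are attack at C2, ligand coupling with retention, and aromatisation to the phenol. The fallback uses known chemistry and runs from 13 back to 16. Dimethyldioxirane (1.0 equiv, acetone/CH2Cl2, −78 °C; vinylogous Rubottom oxidation, the silyl dienol ether reacting much faster than the chain alkenes) attacks C4 anti to the side chain and gives, after aqueous work-up, the trans alcohol (4R,5S)-4-hydroxy-2-methyl-5-GG-cyclohex-2-en-1-one F1. Mitsunobu inversion (4-nitrobenzoic acid, PPh3, DIAD, THF, 0 °C) then gives the cis ester (4S,5S)-2-methyl-4-(4-nitrobenzoyloxy)-5-GG-cyclohex-2-en-1-one F2. K2CO3 in MeOH at 0 °C releases 16.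

**Step 5** risks incomplete regiocontrol in the enol silane (the minor isomer returns racemic 8) and Pd(II) touching the polyene. The fallback runs from 8 back to 11 and fixes the regiochemistry before the reduction. LDA (THF, −78 °C; the only α′-hydrogen sits on the methyl-bearing carbon) followed by PhSSPh gives 6-methyl-6-(phenylsulfanyl)-3-GG-cyclohex-2-en-1-one F3. The CuH reduction of step 4 applied to F3 gives (5S)-2-methyl-2-(phenylsulfanyl)-5-GG-cyclohexan-1-one F4. NaIO4 (MeOH/H2O, 0 °C) gives the sulfoxide (5S)-2-methyl-2-(phenylsulfinyl)-5-GG-cyclohexan-1-one F5, and thermal syn-elimination (toluene, P(OMe)3, 90 °C) gives 11.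

**Step 4** risks lower ee from the racemic, enolisable α′-methyl centre, and the sense of induction is assigned by analogy only. The fallback runs from 8 back to 9 and replaces metal hydride insertion by iminium-ion organocatalysis: transfer hydrogenation with a Hantzsch ester and a chiral primary ammonium salt (valine tert-butyl ester with a chiral BINOL-phosphate counter-anion, Bu2O, 60 °C). It makes no new compound F0.

## Further compounds

F1 | step 7 | (4R,5S)-4-hydroxy-2-methyl-5-GG-cyclohex-2-en-1-one (trans) | CC(C)=CCC/C(C)=C/CC/C(C)=C/CC/C(C)=C/C[C@H]1CC(=O)C(C)=C[C@@H]1O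
F2 | step 7 | (4S,5S)-2-methyl-4-(4-nitrobenzoyloxy)-5-GG-cyclohex-2-en-1-one (cis) | CC(C)=CCC/C(C)=C/CC/C(C)=C/CC/C(C)=C/C[C@H]1CC(=O)C(C)=C[C@H]1OC(=O)c2ccc(cc2)[N+](=O)[O-]
F3 | step 5 | (±)-6-methyl-6-(phenylsulfanyl)-3-GG-cyclohex-2-en-1-one | CC(C)=CCC/C(C)=C/CC/C(C)=C/CC/C(C)=C/CC1=CC(=O)C(C)(Sc2ccccc2)CC1
F4 | step 5 | (5S)-2-methyl-2-(phenylsulfanyl)-5-GG-cyclohexan-1-one (C2 epimers) | CC(C)=CCC/C(C)=C/CC/C(C)=C/CC/C(C)=C/C[C@H]1CC(=O)C(C)(Sc2ccccc2)CC1
F5 | step 5 | (5S)-2-methyl-2-(phenylsulfinyl)-5-GG-cyclohexan-1-one (epimers at C2 and S) | CC(C)=CCC/C(C)=C/CC/C(C)=C/CC/C(C)=C/C[C@H]1CC(=O)C(C)(S(=O)c2ccccc2)CC1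
F0 | step 4 | none | none
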